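The last reading of oak stands at 80.0 min, while the asked course runs to 4.0 h, so the reckoning has to carry well past the data.

| flask | substrate | partner | protic impurity | remark | time |
|---|---|---|---|---|---|
| oak | 2 M | 2.6 M | 0.040 M | the very flask that is asked about, followed so far |  |
| birch | 1.3 M | 2.6 M | 0.040 M | run made earlier |  |
| flask | 2.0 M | 2.60 M | 0.0400 M |  | 4.0 h |

- oak (time / min: target / %): 10.0: 1; 25.0: 12; 50.0: 24; 80.0: 37
- birch (time / min: target / %): 8.00: 1; 20.0: 9; 40.0: 20; 90.0: 41

(standard deviation of a reading: 1.5 percentage points)

- amount of target in percent of the substrate charged, at 12 min, 1.0 h and 4.0 h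

- the analysis behind the earlier runs scatters by 1.5 percentage points, standard deviation

From 25.0 min to 80.0 min, oak gains a fraction 0.00455 /min of its substrate charge, and from 20.0 min to 90.0 min birch gains 0.00457 /min. At equal partner, the molar rate therefore runs with substrate, within the scatter. The bench rule holds a partner in excess constant, which makes the reaction pseudo-first-order. Applied to those two oak readings, it gives 76.2% at 4.0 h.

The rule ends where substrate can consume a large share of the partner. If each protic impurity quenches one partner, the free partner is F = 2.56 M. The free excess E, which is F over the substrate charge, is then 1.28 in oak. Substrate is the limiting reagent, but its full conversion takes 78.1% of F, so a constant partner is a poor reckoning for oak.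

The reckoning here therefore lets partner fall. Let y be the fraction of charge turned to target. With the rate proportional to substrate left and free partner left, θ = ln[(E − y)/(E(1 − y))] grows evenly with time. Oak gives θ = 0.0294 at 25.0 min and 0.121 at 80.0 min, a pace of 0.0998 /h. Carried on, this gives 29.5% at 1.0 h and 68.4% at 4.0 h. Interpolating between the readings gives 2.47% at 12 min.

The forecast gives 3%, 28.5% and 67%, and says of its last figure: “The 4 h value is a long extrapolation.”

Oak gives 3.52%, 28.8% and 68.3%, and the forecast held.

substrate → intermediate C (k = 5.00 /h); substrate + target → side product (k = 0.0520 /M/h); partner + protic impurity → quenched reagent (k = 150 /M/h); substrate → intermediate A (k = 0.230 /h); intermediate A ⇌ intermediate B (K = 47.0, k = 0.0940 /h); partner + intermediate C → target (k = 0.200 /M/h) At 2.00 h, oak holds 0% substrate and 46.9% intermediate C. With E, target at 4.0 h leaves 45.9% of the partner charge, and oak holds 45.9%. In birch, E is 1.97, and by it the 41% read at 90.0 min leaves 78.0% of the partner charge.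

(The data are simulated with constants of no real substance, and the scatter is random.)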